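## Retrosynthetic overview
1. The α‑methylene lactone comes last, by amine‑N‑oxide (Cope) elimination of a masked dimethylaminomethyl lactone. The C4 tertiary carbinol comes from a chelation‑directed methyl‑cerium addition to the C4 ketone of a cyclodecane‑1,6‑dione.
2. The 10‑membered carbocycle is unveiled by ozonolytic cleavage of the tetrasubstituted ring‑fusion alkene of a bicyclic octalin (a 6‑6 to 10 ring expansion). That octalin is the Birch dearomatisation product of a tetralin.
3. Before ring opening, the trans‑fused γ‑lactone and the C5 acyloxy group are built on the rigid six‑membered ring B (α‑oxygenation, α′‑alkylation, ketone reduction, lactonisation).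
4. Ring order: the bicycle (Birch) comes first, then the γ‑lactone on ring B, then the 10‑membered ring by fusion‑bond cleavage.

Assumptions:
- The tetralin C1 methyl (it becomes C10) is left racemic, so compounds 8–20 are C10 epimer mixtures. Once the ring is opened, C10 sits α to the C9 ketone and is assumed to equilibrate (Et3N‑treated silica work‑up) to the target 10R isomer.
- D‑Proline is assumed to give the drawn C5 configuration. L‑Proline is used if the opposite enantiomer is obtained.
- The acyl group encoded in the target SMILES is (R)‑2‑methylbutanoyl.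
- Target configuration: (4S,5R,6S,7S,10R), in germacranolide numbering.

## Route

**Step 1**
Reactants: 1 (6‑methoxy‑1‑tetralone); 2 (methylmagnesium bromide)
Product: 3 (6‑methoxy‑1‑methyl‑1,2,3,4‑tetrahydronaphthalen‑1‑ol, racemic)
Conditions: MeMgBr (1.5 equiv), THF, 0 °C to rt; aq. NH4Cl
Reagents that add atoms: MeMgBr, C[Mg]Br
Why: Grignard 1,2‑addition to the aryl ketone installs the future C10 methyl, and the non‑acidic quench avoids dehydration.

**Step 2**
Reactants: 3
Product: 4 (6‑methoxy‑1‑methyltetralin, racemic)
Conditions: Et3SiH (3 equiv), TFA, CH2Cl2, 0 °C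
Reagents that add atoms: none
Why: Ionic hydrogenation (Kursanov–Parnes) proceeds through the tertiary benzylic cation, which is stabilised by the para‑OMe. The C1 centre stays racemic by design (see Assumptions).

**Step 3**
Reactants: 4
Product: 5 (6‑methoxy‑1‑methyl‑1,2,3,4,5,8‑hexahydronaphthalene)
Conditions: Li, NH3(l), THF, t‑BuOH, −78 to −33 °C; NH4Cl
Reagents that add atoms: none
Why: Birch dearomatisation keeps the OMe carbon and both alkyl‑bearing ring‑fusion carbons sp2, so the 1,4‑diene is the methyl enol ether plus the tetrasubstituted ring‑fusion alkene (the C4=C9 bond to be cleaved later).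

**Step 4**
Reactants: 5; water
Product: 6 (5‑methyl‑3,4,5,6,7,8‑hexahydronaphthalen‑2(1H)‑one, the β,γ‑unsaturated ketone)
Conditions: aq. (CO2H)2, THF, rt
Reagents that add atoms: water, O
Why: Mild enol‑ether hydrolysis gives the ketone (future C6) and leaves the fusion alkene unconjugated (stronger acid would conjugate it).

**Step 5**
Reactants: 6; 7 (nitrosobenzene)
Product: 8 ((1S)‑5‑methyl‑1‑[(phenylamino)oxy]‑hexahydronaphthalen‑2(1H)‑one; C5 oxygenated)
Conditions: PhNO (1.2 equiv), D‑proline (20 mol%), DMSO, rt
Reagents that add atoms: nitrosobenzene, O=Nc1ccccc1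
Why: The proline enamine forms at the allylic α‑CH2 (C5) and undergoes an O‑selective nitroso‑aldol (organocatalytic α‑aminoxylation). The catalyst face selectivity sets the C5 absolute configuration.

**Step 6**
Reactants: 8
Product: 9 ((1S)‑1‑hydroxy‑5‑methyl‑3,4,5,6,7,8‑hexahydronaphthalen‑2(1H)‑one)
Conditions: CuSO4·5H2O (cat.), MeOH, rt
Reagents that add atoms: none
Why: Cu(II) cleaves the N–O bond under neutral conditions to give the α‑hydroxy ketone without epimerising C5.

**Step 7**
Reactants: 9; 10 ((R)‑2‑methylbutanoic acid)
Product: 11 (C5 (R)‑2‑methylbutanoate of 9)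
Conditions: DCC, DMAP (cat.), CH2Cl2, 0 °C
Reagents that add atoms: (R)‑2‑methylbutanoic acid, CC[C@@H](C)C(=O)O
Why: Steglich esterification of the secondary alcohol installs the final C5 acyl group early, and the acid stereocentre is untouched.

**Step 8**
Reactants: 11; 12 (ethyl bromoacetate)
Product: 13 (C7‑CH2CO2Et ketone; C5 and C7 substituents cis‑1,3)
Conditions: (i) pyrrolidine, TsOH (cat.), PhMe, Dean–Stark; (ii) BrCH2CO2Et, MeCN, 80 °C; (iii) AcOH/H2O, 60 °C
Reagents that add atoms: ethyl bromoacetate, BrCC(=O)OCC (adds CH2CO2Et)
Why: Stork enamine alkylation occurs regiospecifically at the unhindered α′‑CH2 (C7), because the C5 side is tertiary. Iminium–enamine exchange during hydrolysis lets C7 settle with its substituent equatorial, cis‑1,3 to the equatorial C5 acyloxy group. C5–H is never enolised, so the C5 configuration is kept.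

**Step 9**
Reactants: 13
Product: 14 (hydroxy ester; 5,6‑trans, 6,7‑trans)
Conditions: NaBH4, EtOH, −20 °C
Reagents that add atoms: none
Why: Hydride attacks the C6 ketone axially, giving the equatorial alcohol trans to both equatorial neighbours (the target's 5,6‑trans and 6,7‑trans pattern). The esters and the alkene are untouched.

**Step 10**
Reactants: 14
Product: 15 (trans‑fused γ‑lactone)
Conditions: TsOH (cat.), PhMe, 80 °C (−EtOH)
Reagents that add atoms: none
Why: Acid‑catalysed lactonisation of the trans‑diequatorial hydroxy ester gives the 6,7‑trans γ‑lactone, which is the target's ring fusion.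

**Step 11**
Reactants: 15; 16 (Eschenmoser's salt)
Product: 17 (α‑(dimethylaminomethyl) lactone; C11 epimeric mixture)
Conditions: LDA (1.1 equiv), THF, −78 °C; then Me2N+=CH2 I−, −78 to 0 °C
Reagents that add atoms: Eschenmoser's salt, C[N+](C)=C.[I-] (adds CH2NMe2)
Why: Lactone‑enolate Mannich reaction. The lactone α‑H (pKa about 25) is removed in preference to the hindered branched ester α‑H. The adduct is a stable masked α‑methylene lactone, and the C11 stereochemistry is irrelevant because it is destroyed in Step 14.

**Step 12**
Reactants: 17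
Product: 18 (10‑membered cyclodecane‑1,6‑dione lactone; C4 and C9 ketones)
Conditions: TFA (1.0 equiv), CH2Cl2/MeOH; O3, −78 °C; then Me2S; NaHCO3 wash
Reagents that add atoms: ozone, O=[O+][O-]
Why: Proposed new method: ozonolysis of the electron‑rich tetrasubstituted ring‑fusion alkene cleaves the C4–C9 bond and converts the bicycle into the 10‑membered ring with the stereocentres at C5, C6 and C7 untouched. The mechanism is the same as the known ozonolysis of Δ9,10‑octalin to cyclodecane‑1,6‑dione. The amine is protonated so it survives, the lactone and esters are inert, and C10 becomes epimerisable.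

**Step 13**
Reactants: 18; 19 (methylcerium dichloride)
Product: 20 (amine‑protected target: C4 tertiary carbinol, 4S)
Conditions: MeLi (3 equiv) + CeCl3 (3 equiv), THF, −78 °C; NH4Cl at −78 °C
Reagents that add atoms: MeCeCl2, C[Ce](Cl)Cl (adds CH3)
Why: Proposed new method: the non‑basic organocerium adds to the more electrophilic α‑acyloxy ketone (C4) rather than the α‑methyl‑flanked C9 ketone. Ce‑chelation by the C5 acyloxy oxygen directs methyl delivery (Cram‑chelate model) to give the C4‑OH anti to C5‑O, as in the target. The closest known reaction is RCeCl2 addition to α‑alkoxy ketones.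

**Step 14**
Reactants: 20
Product: 21 (Ineupatorolide A)
Conditions: mCPBA (1.1 equiv), CH2Cl2, 0 °C; then PhMe, 60 °C
Reagents that add atoms: none
Why: Amine‑N‑oxide syn (Cope) elimination unmasks the exocyclic methylene lactone under neutral conditions. The tertiary alcohol, ketone and esters are tolerated, and no stereocentre is touched.

## Compound list
1 | 6‑methoxy‑1‑tetralone | COc1ccc2c(c1)CCCC2=O | starting material
2 | methylmagnesium bromide | C[Mg]Br | starting material
3 | 6‑methoxy‑1‑methyl‑1,2,3,4‑tetrahydronaphthalen‑1‑ol | COc1ccc2c(c1)CCCC2(C)O | intermediate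
4 | 6‑methoxy‑1‑methyltetralin | COc1ccc2c(c1)CCCC2C | intermediate
5 | 6‑methoxy‑1‑methyl‑1,2,3,4,5,8‑hexahydronaphthalene | COC1=CCC2=C(C1)CCCC2C | intermediate
6 | 5‑methyl‑3,4,5,6,7,8‑hexahydronaphthalen‑2(1H)‑one | O=C1CCC2=C(C1)CCCC2C | intermediate
7 | nitrosobenzene | O=Nc1ccccc1 | starting material
8 | α‑(phenylamino)oxy ketone (C5‑oxygenated) | O=C1CCC2=C([C@@H]1ONc3ccccc3)CCCC2C | intermediate
9 | α‑hydroxy ketone | O=C1CCC2=C([C@@H]1O)CCCC2C | intermediate
10 | (R)‑2‑methylbutanoic acid | CC[C@@H](C)C(=O)O | starting material
11 | C5 (R)‑2‑methylbutanoate ketone | O=C1CCC2=C([C@@H]1OC(=O)[C@H](C)CC)CCCC2C | intermediate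
12 | ethyl bromoacetate | BrCC(=O)OCC | starting material
13 | C7‑CH2CO2Et ketone | O=C1[C@H](CC(=O)OCC)CC2=C([C@@H]1OC(=O)[C@H](C)CC)CCCC2C | intermediate
14 | hydroxy ester (C6‑OH) | CCOC(=O)C[C@@H]1CC2=C(CCCC2C)[C@H](OC(=O)[C@H](C)CC)[C@H]1O | intermediate
15 | trans‑fused γ‑lactone octalin | O=C1C[C@@H]2CC3=C(CCCC3C)[C@H](OC(=O)[C@H](C)CC)[C@H]2O1 | intermediate
16 | Eschenmoser's salt | C[N+](C)=C.[I-] | starting material
17 | Mannich base lactone | O=C1C(CN(C)C)[C@@H]2CC3=C(CCCC3C)[C@H](OC(=O)[C@H](C)CC)[C@H]2O1 | intermediate
18 | cyclodecane‑1,6‑dione lactone | O=C1C(CN(C)C)[C@@H]2CC(=O)C(C)CCCC(=O)[C@H](OC(=O)[C@H](C)CC)[C@H]2O1 | intermediate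
19 | methylcerium dichloride | C[Ce](Cl)Cl | starting material (reagent)
20 | amine‑protected Ineupatorolide A | CN(C)CC1C(=O)O[C@@H]2[C@@H](OC(=O)[C@H](C)CC)[C@@](C)(O)CCCC(C)C(=O)C[C@@H]12 | intermediate
21 | Ineupatorolide A | C=C1C(=O)O[C@@H]2[C@@H](OC(=O)[C@H](C)CC)[C@@](C)(O)CCC[C@@H](C)C(=O)C[C@@H]12 | target

## Totals
Total steps: 14. Longest linear sequence: 14 (from 1).

## Three steps most likely to fail
1. **Step 13, chemoselective and stereoselective C4 methylation.** It may add to both ketones, or chelation control may be weak with an acyloxy donor. Fallback: change the approach by converting the C4 ketone to an exocyclic methylene (Petasis/Tebbe olefination, with C9 transiently masked as a hemiketal), then form the tertiary alcohol by Mukaiyama hydration (Co(acac)2, PhSiH3, O2).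
2. **Step 12, ozonolysis.** Over‑oxidation, incomplete amine protection or transannular aldol of the 1,6‑dione could occur. Fallback: cleave the fusion alkene stepwise by forced OsO4/TMEDA dihydroxylation followed by Pb(OAc)4 glycol cleavage, with the amine kept as its ammonium salt.
3. **Step 8, C7 stereocontrol and C5 integrity.** The cis‑1,3 relationship at C7 may not be reached, or C5 may epimerise. Fallback: build the trans C6–O/C7–C bond pair by epoxide opening instead. Convert 9 to the C6=C7 alkene, apply anti‑epoxidation (mCPBA, anti to the acyloxy group), and open with a lithium ester enolate by trans‑diaxial attack at C7.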